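## The problem

Compound 23, (3S,5S,6S,3'R)-7',8'-didehydro-5,6-dihydro-β,β-carotene-3,5,6,3'-tetrol (descriptors as drawn; carotenoid numbering, ring B unprimed), is a C40 carotenoid whose two six-membered end groups are not fused but joined through an eighteen-carbon chain (C7–C15, C15'–C7') that carries four methyl branches, eight E double bonds and one triple bond (C7'≡C8'). Ring A (C1'–C6', a cyclohexene) has a single secondary carbinol, C3', too remote to give or receive stereocontrol, so it must come from an enantiopure building block. Ring B (C1–C6, a cyclohexane) has three stereocentres: secondary C3, the methyl-bearing tertiary carbinol C5 and the tertiary carbinol C6, with 3-OH and 5-OH cis and 6-OH trans to both. C3 can direct the oxygenation at C5, and the methyl groups on C1 and C5 can then direct bond formation at C6. C6 is the hard centre: fully substituted, flanked by quaternary C1 and C5, and bonded to the chain at C7. The polyene is sensitive to light, oxygen, acid and heat, the C9'=C10' bond beside the triple bond loses its geometry easily, and the allylic tertiary 6-hydroxyl ionises with acid, so late steps must be basic or neutral and deprotection must use fluoride. The enabling feature is that C6 is a carbinol carbon bearing an unsaturated carbon, so the C6–C7 bond corresponds to addition of a C7 acetylide to a C6 ketone. That ketone cannot enolise, its chair has two syn-axial methyl groups on one face, and the new 6-hydroxyl is the only hydroxyl placed to direct hydride to an alkyne, which distinguishes C7≡C8 from C7'≡C8'.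

## Retrosynthesis

**23 ⇒ 22 ⇒ 21.** The three hydroxyls at C3, C5 and C3' are masked as silyl ethers (two tert-butyldimethylsilyl, one trimethylsilyl at the tertiary O5), all removable by fluoride. The C7=C8 double bond of 22 is traced to the C7≡C8 triple bond of the propargylic alcohol 21. This is preferred to forming C7=C8 by olefination because a propargylic alcohol is reduced to the E-alkene by hydroxyl-directed trans-hydroalumination, which fixes the geometry mechanistically and cannot touch C7'≡C8'. The forward steps must be one directed reduction and one fluoride treatment.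

**21 ⇒ 19 + 8 (C6–C7).** Cutting C6–C7 divides 21 into the ring-A C31 polyenyne 19 (fragment 2, terminal alkyne at C7) and the ring-B ketone 8 (fragment 1, nine ring carbons). This cut removes the chain and the most congested stereocentre together; a cut inside the chain would leave C6 to be built earlier and carried through chain extensions. The ketone 8 has only two stereocentres and no polyene. The forward reaction needs an alkynyllithium to add to a hindered but non-enolisable ketone from the face opposite the syn-axial methyl groups on C1 and C5.

**8 ⇒ 6 ⇒ 4 ⇒ 3 ⇒ 2 ⇒ 1.** The tertiary silyloxy group at C5 of 8 is traced to a Rubottom oxidation of the silyl enol ether 6, which places the oxygen and its trimethylsilyl group in one operation. Enolisation of ketone 4 can only go toward the methyl-bearing carbon, because the other α-carbon is quaternary, so regiochemistry is not an issue. Ketone 4 is the silyl ether of (4R,6R)-4-hydroxy-2,2,6-trimethylcyclohexanone 3, reached from ketoisophorone 1 by two reductions via dione 2. The methyl-bearing stereocentre of 2 relays chirality to C4 in the second reduction and is then erased on enolisation. The forward oxidation must deliver oxygen to the enol ether face cis to the 4-silyloxy group.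

**19 ⇒ 16 + 18; 16 ⇒ 14 + 15; 18 ⇒ 11.** The chain is cut at C11=C12 and C11'=C12', the two disubstituted double bonds next to the central C10 unit. This gives the C10 dialdehyde 15, the C6 enynyl phosphonium salt 18 (from enynol 11) and the ring-A C15 phosphonium salt 14. These cuts use a symmetric, available dialdehyde once at each end and place both new double bonds at unhindered disubstituted positions. The forward Wittig reactions must be E-selective and must not scramble the enyne double bonds C9=C10 and C9'=C10'; tributylphosphonium salts are chosen for this reason.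

**14 ⇒ 12 ⇒ 10 + 11; 10 ⇒ 4.** The ring-A C15 unit is cut at C6'–C7' into enol triflate 10 and the same enynol 11, to be joined by Sonogashira coupling. Triflate 10 comes from ketone 4, so one enantiopure intermediate serves both rings and one enynol serves both enyne termini. The coupling must retain the E geometry of 11 and tolerate the free allylic alcohol.

## Roads not taken

**Alternative 1:** The cut is the C6'–C7' bond between ring A and the triple bond. In the forward direction Pd(PPh3)4 and CuI with an amine would couple enol triflate 10 with the terminal alkyne of the ring-B C31 triol polyenyne A1 to give the target carrying only the ring-A silyl ether, A2.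
- Merits: the last C–C bond forms under mild, nearly neutral conditions with no stereocentre at stake; the coupling type is the one step 7 relies on; only one silyl group would remain to be removed.
- Weak points: the step does nothing for C6. A1 must already contain ring B with its C6–C7 bond, so an acetylide addition is still needed, only earlier, and the acid-sensitive 5,6-diol must then survive two chain extensions. A1 is a free triol with a terminal enyne on a long polyene, exposed to copper and amine, where oxidative alkyne dimerisation and loss of geometry at C9' compete. The chain is built linearly from ring B, so the longest sequence grows.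
- Comparison: as a final coupling, A1 with 10 is probably more dependable than the addition of 20 to 8, and it ends with one protecting group instead of three. The chosen plan sets against this that the difficult bond and the last stereocentre form in the convergent step, that ring B enters as a five-step ketone, and that the palladium coupling is still used, but on the inexpensive enynol 11.

**Alternative 2:** The cut is the C7=C8 double bond. The ylide from the ring-A C30 phosphonium bromide A4 (NaOCH3) would condense with the silylated ring-B C6 carbaldehyde A3 to give the target silylated on ring B, A5.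
- Merits: no triple bond is ever present at C7–C8, so no hydride reduction is needed at the C40 stage and two alkynes need not be told apart; Wittig condensation is the standard carotenoid coupling.
- Weak points: A3 is an aldehyde on a fully substituted carbon between two quaternary centres and carries an α-silyloxy group, so condensation with a bulky C30 ylide should be slow. The semi-stabilised ylide gives no assurance of E geometry at C7=C8 and is delocalised into C9=C10. A3 still requires a one-carbon nucleophile to be added to ketone 8 with the same facial demand, followed by oxidation-state adjustment and silylation of the hindered 6-hydroxyl.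
- Comparison: this road is better in avoiding a reduction on the finished skeleton. The chosen plan sets against it that the reduction is directed and chemoselective by design, that C7=C8 geometry follows from mechanism, and that a slim sp-hybridised nucleophile is the best match for this ketone.

**Alternative 3:** The cut is the central C15=C15' double bond. The anion of the ring-A C20 benzothiazolyl sulfone A6 (KN(SiMe3)2) would add to the ring-B C20 aldehyde A7 and, after Smiles rearrangement and loss of SO2, give the fully silylated target A8.
- Merits: this is the most convergent plan (two C20 halves); the coupling site is unhindered and remote from every stereocentre; E-selectivity at a disubstituted polyene double bond is usually good; no organolithium meets the polyene.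
- Weak points: A7 must itself be made from ketone 8 by acetylide addition, reduction and two chain extensions with the tertiary allylic oxygen on board, so the C6 problem is only moved. A6 needs a thioether oxidation in the presence of an enyne. Both halves are long, and the hindered 6-hydroxyl must be silylated and later freed.
- Comparison: the coupling itself is arguably the safest of the four, and convergence is better. The chosen plan sets against this a lower total step count, a stereocentre created in the coupling step, and no protecting group on the 6-oxygen.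

Key step: step 12

Remark: the configuration worked to is 3S,5S,6S,3'R as drawn, i.e. 3-OH and 5-OH cis on ring B and 6-OH trans to both.
Remark: in step 1 the reducing equivalents come from the yeast's metabolism of sucrose, so no defined stoichiometric co-product is assigned to that step.
Remark: all operations on polyenes (from step 9 on) are to be run under argon in dim light.

## Route

Step 1
Reactants: 1 ketoisophorone (2,6,6-trimethylcyclohex-2-ene-1,4-dione)
Product: 2 (6R)-2,2,6-trimethylcyclohexane-1,4-dione
Conditions: baker's yeast (Saccharomyces cerevisiae), sucrose, H2O, 30 °C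
Reagents that add atoms: none
Why: Biocatalytic conjugate reduction of the enedione C=C by the yeast ene-reductase, a long-established transformation of this substrate, should set the methyl-bearing centre as R; the reaction is stopped at the dione stage before carbonyl reduction sets in.

Step 2
Reactants: 2 (6R)-2,2,6-trimethylcyclohexane-1,4-dione
Product: 3 (4R,6R)-4-hydroxy-2,2,6-trimethylcyclohexanone
Conditions: LiBH(s-Bu)3, THF, −78 °C; then H2O
Reagents that add atoms: none
Why: Chemo- and diastereoselective hydride reduction: the bulky trialkylborohydride should reach only the C4 carbonyl (C1 is flanked by a quaternary and a tertiary carbon), and the axial methyl on C2 blocks the axial trajectory, so hydride enters equatorially and gives the axial 4-hydroxyl trans to the 6-methyl (4R).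

Step 3
Reactants: 3 (4R,6R)-4-hydroxy-2,2,6-trimethylcyclohexanone
Product: 4 (4R,6R)-4-(tert-butyldimethylsilyloxy)-2,2,6-trimethylcyclohexanone
Conditions: t-BuMe2SiCl, imidazole, DMF, rt
Reagents that add atoms: tert-butyldimethylsilyl chloride, CC(C)(C)[Si](C)(C)Cl
Why: Standard imidazole-promoted silylation of a secondary alcohol; the ether is stable to every later step and is removed by fluoride at the end.

Step 4
Reactants: 4 (4R,6R)-4-(tert-butyldimethylsilyloxy)-2,2,6-trimethylcyclohexanone
Product: 6 (4R)-4-(tert-butyldimethylsilyloxy)-2,6,6-trimethyl-1-(trimethylsilyloxy)cyclohex-1-ene, via lithium enolate 5 (not isolated)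
Conditions: LiN(i-Pr)2, THF, −78 → 0 °C; Me3SiCl, −78 °C → rt
Reagents that add atoms: chlorotrimethylsilane, C[Si](C)(C)Cl
Why: Silyl enol ether formation by amide deprotonation and O-silylation; only the methyl-bearing α-carbon has a hydrogen, so a single regioisomer can form, and the relay stereocentre is deliberately erased here.

Step 5
Reactants: 6 (4R)-4-(tert-butyldimethylsilyloxy)-2,6,6-trimethyl-1-(trimethylsilyloxy)cyclohex-1-ene
Product: 8 (2S,4S)-4-(tert-butyldimethylsilyloxy)-2,6,6-trimethyl-2-(trimethylsilyloxy)cyclohexanone (fragment 1), via silyloxy epoxide 7 (not isolated)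
Conditions: m-CPBA, NaHCO3, CH2Cl2, −20 → 0 °C
Reagents that add atoms: 3-chloroperbenzoic acid, OOC(=O)c1cccc(Cl)c1
Why: Rubottom oxidation: the peracid epoxidises the enol ether, the silyloxy epoxide 7 opens to an oxocarbenium ion and a 1,4-silyl shift gives the α-silyloxy ketone with the trimethylsilyl group already on the new tertiary oxygen. In the half-chair with the 4-silyloxy group equatorial, the pseudoaxial methyl of the gem-dimethyl carbon shields the face anti to that group, so oxygen should enter cis to it (2S). The buffered, non-hydrolytic work-up is meant to keep the trimethylsilyl ether.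

Step 6
Reactants: 4 (4R,6R)-4-(tert-butyldimethylsilyloxy)-2,2,6-trimethylcyclohexanone
Product: 10 (4R)-4-(tert-butyldimethylsilyloxy)-2,6,6-trimethylcyclohex-1-en-1-yl trifluoromethanesulfonate, via potassium enolate 9 (not isolated)
Conditions: KN(SiMe3)2, THF, −78 → 0 °C; PhN(SO2CF3)2, −78 °C → rt
Reagents that add atoms: N-phenylbis(trifluoromethanesulfonimide), O=S(=O)(N(c1ccccc1)S(=O)(=O)C(F)(F)F)C(F)(F)F
Why: Enol triflate formation: the potassium amide removes the only α-hydrogen of 4, so a single enolate regioisomer forms, and the potassium enolate, which is less aggregated and more reactive at oxygen than its lithium counterpart, is O-sulfonylated by the N-phenyl triflimide, the standard way to alkenyl triflates of hindered 2,2,6-trisubstituted cyclohexanones.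

Step 7
Reactants: 10 (4R)-4-(tert-butyldimethylsilyloxy)-2,6,6-trimethylcyclohex-1-en-1-yl trifluoromethanesulfonate; 11 (E)-3-methylpent-2-en-4-yn-1-ol
Product: 12 (2E)-5-[(4R)-4-(tert-butyldimethylsilyloxy)-2,6,6-trimethylcyclohex-1-en-1-yl]-3-methylpent-2-en-4-yn-1-ol
Conditions: Pd(PPh3)4 (cat.), CuI (cat.), i-Pr2NH, THF, rt
Reagents that add atoms: none
Why: Sonogashira coupling of an alkenyl triflate with a terminal alkyne forms the C6'–C7' bond; the zerovalent palladium catalyst inserts into the C–O bond of the hindered triflate, the free allylic alcohol is tolerated, and the E geometry of 11 is not touched.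

Step 8
Reactants: 12 (2E)-5-[(4R)-4-(tert-butyldimethylsilyloxy)-2,6,6-trimethylcyclohex-1-en-1-yl]-3-methylpent-2-en-4-yn-1-ol
Product: 14 tributyl{(2E)-5-[(4R)-4-(tert-butyldimethylsilyloxy)-2,6,6-trimethylcyclohex-1-en-1-yl]-3-methylpent-2-en-4-yn-1-yl}phosphonium bromide, via allylic bromide 13 (not isolated)
Conditions: CBr4, PPh3, CH2Cl2, −20 → 0 °C; filtration through SiO2; then P(n-Bu)3, EtOAc, rt
Reagents that add atoms: carbon tetrabromide, BrC(Br)(Br)Br; tributylphosphine, CCCCP(CCCC)CCCC
Why: Appel bromination under non-acidic conditions (the silyl ether survives) followed by SN2 quaternisation of the reactive allylic bromide with the nucleophilic trialkylphosphine; the salt should precipitate and be freed of phosphine oxide by washing.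

Step 9
Reactants: 14 the ring-A C15 tributylphosphonium bromide; 15 (2E,4E,6E)-2,7-dimethylocta-2,4,6-trienedial
Product: 16 (2E,4E,6E,8E,10E)-13-[(4R)-4-(tert-butyldimethylsilyloxy)-2,6,6-trimethylcyclohex-1-en-1-yl]-2,7,11-trimethyltrideca-2,4,6,8,10-pentaen-12-ynal (C25 aldehyde)
Conditions: NaOCH3, CH2Cl2/CH3OH, 0 °C → rt, dark, 15 in excess
Reagents that add atoms: none
Why: Wittig olefination forms C11'=C12'; allylic trialkylphosphonium ylides are known to favour E-alkenes, and excess dialdehyde together with the lower electrophilicity of the extended product aldehyde should hold the reaction at mono-condensation.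

Step 10
Reactants: 11 (E)-3-methylpent-2-en-4-yn-1-ol
Product: 18 tributyl[(2E)-3-methylpent-2-en-4-yn-1-yl]phosphonium bromide, via enynyl bromide 17 (not isolated)
Conditions: PBr3, Et2O, −10 °C; then P(n-Bu)3, EtOAc, rt
Reagents that add atoms: phosphorus tribromide, BrP(Br)Br; tributylphosphine, CCCCP(CCCC)CCCC
Why: Classical bromination of this allylic alcohol followed by SN2 quaternisation; the volatile bromide is used crude and the terminal alkyne needs no protection.

Step 11
Reactants: 16 the C25 aldehyde; 18 tributyl[(2E)-3-methylpent-2-en-4-yn-1-yl]phosphonium bromide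
Product: 19 (3'R)-3'-(tert-butyldimethylsilyloxy) ring-A C31 polyenyne (fragment 2): ring A joined through C7'≡C8' to the all-E heptaene C9'–C10 that ends in the terminal alkyne C8≡C7–H
Conditions: NaOCH3, CH2Cl2/CH3OH, 0 °C → rt, dark
Reagents that add atoms: none
Why: Second Wittig olefination forms C11=C12 with the same E preference; methoxide generates the ylide without deprotonating the terminal alkyne, and the salt is used in excess so that the valuable aldehyde is consumed.

Step 12
Reactants: 19 ring-A C31 polyenyne (fragment 2); 8 (2S,4S)-4-(tert-butyldimethylsilyloxy)-2,6,6-trimethyl-2-(trimethylsilyloxy)cyclohexanone (fragment 1)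
Product: 21 (3S,5S,6R,3'R)-3,3'-bis(tert-butyldimethylsilyloxy)-5-(trimethylsilyloxy)-7,8,7',8'-tetradehydro-5,6-dihydro-β,β-caroten-6-ol, via lithium acetylide 20 (not isolated)
Conditions: LiN(SiMe3)2, THF, −78 °C; then 8 (1.5 equiv), −78 → −20 °C; AcOH, −78 °C
Reagents that add atoms: none
Why: LiN(SiMe3)2 removes the terminal C7–H of 19 to give acetylide 20, which adds to the C6 carbonyl of 8 in a 1,2-addition of an alkynyllithium to a ketone, the reaction type long used to attach ethynyl and enynyl units to 2,2,6-trisubstituted cyclohexanones; it forms the C6–C7 bond and the C6 stereocentre and closes no ring. Ketone 8 has no α-hydrogen, so the basic acetylide cannot enolise it; the only competitor is slow addition, answered by an excess of the inexpensive ketone and, if needed, anhydrous CeCl3 as activator. The stereocentre is under substrate control: in the chair with both silyloxy groups equatorial, the C5 methyl and one C1 methyl are syn-axial on the face anti to the silyloxy groups, so the rod-shaped nucleophile should enter along the axial direction of C6 from the other face. C7 then becomes axial and cis to O5, and the new hydroxyl equatorial and trans to O5, which is 6R in 21 and becomes 6S once C7 is an alkene carbon. The step needs facial selectivity (secured as described) and chemoselectivity (the ketone is the only electrophile; silyl ethers and polyene are inert at this temperature). Protonation with AcOH at −78 °C is meant to forestall silyl transfer from O5 to the new alkoxide; the equilibrium should in any case leave silicon on O5, since the propargylic alkoxide is the better stabilised anion.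

Step 13
Reactants: 21 the 7,8-didehydro C40 propargylic alcohol
Product: 22 (3S,5S,6S,3'R)-3,3'-bis(tert-butyldimethylsilyloxy)-5-(trimethylsilyloxy)-7',8'-didehydro-5,6-dihydro-β,β-caroten-6-ol
Conditions: NaAlH2(OCH2CH2OCH3)2, THF, 0 °C → rt; then aq. KNaC4H4O6
Reagents that add atoms: none
Why: Hydroxyl-directed trans-hydroalumination of a propargylic alcohol: the 6-alkoxyaluminium hydride delivers hydride to C7, aluminium closes a five-membered ring onto C8, and protonolysis gives the E-alkene. C7'≡C8' has no neighbouring hydroxyl and should not react, and silyl ethers tolerate the reagent.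

Step 14
Reactants: 22 the tris-silylated tetrol
Product: 23 (3S,5S,6S,3'R)-7',8'-didehydro-5,6-dihydro-β,β-carotene-3,5,6,3'-tetrol (CNP0160593.1)
Conditions: n-Bu4NF, THF, 0 °C → rt
Reagents that add atoms: none
Why: Fluoride cleavage of the trimethylsilyl and both tert-butyldimethylsilyl ethers under non-acidic conditions, which spares the acid-labile allylic tertiary 6-hydroxyl and the polyene; no stereocentre is affected.

## Compound list

1 | ketoisophorone (2,6,6-trimethylcyclohex-2-ene-1,4-dione) | CC1=CC(=O)CC(C)(C)C1=O | starting material
2 | (6R)-2,2,6-trimethylcyclohexane-1,4-dione | O=C1C(C)(C)CC(=O)C[C@H]1C | intermediate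
3 | (4R,6R)-4-hydroxy-2,2,6-trimethylcyclohexanone | O=C1C(C)(C)C[C@H](O)C[C@H]1C | intermediate
4 | (4R,6R)-4-(tert-butyldimethylsilyloxy)-2,2,6-trimethylcyclohexanone | O=C1C(C)(C)C[C@H](O[Si](C)(C)C(C)(C)C)C[C@H]1C | intermediate
5 | lithium (4R)-4-(tert-butyldimethylsilyloxy)-2,6,6-trimethylcyclohex-1-en-1-olate | CC1=C(O[Li])C(C)(C)C[C@H](O[Si](C)(C)C(C)(C)C)C1 | intermediate
6 | (4R)-4-(tert-butyldimethylsilyloxy)-2,6,6-trimethyl-1-(trimethylsilyloxy)cyclohex-1-ene | CC1=C(O[Si](C)(C)C)C(C)(C)C[C@H](O[Si](C)(C)C(C)(C)C)C1 | intermediate
7 | 1,2-epoxide of 6, oxirane oxygen cis to the 4-silyloxy group | C[C@@]12O[C@]1(O[Si](C)(C)C)C(C)(C)C[C@H](O[Si](C)(C)C(C)(C)C)C2 | intermediate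
8 | (2S,4S)-4-(tert-butyldimethylsilyloxy)-2,6,6-trimethyl-2-(trimethylsilyloxy)cyclohexanone (fragment 1) | O=C1C(C)(C)C[C@H](O[Si](C)(C)C(C)(C)C)C[C@]1(C)O[Si](C)(C)C | intermediate
9 | potassium (4R)-4-(tert-butyldimethylsilyloxy)-2,6,6-trimethylcyclohex-1-en-1-olate | CC1=C(O[K])C(C)(C)C[C@H](O[Si](C)(C)C(C)(C)C)C1 | intermediate
10 | (4R)-4-(tert-butyldimethylsilyloxy)-2,6,6-trimethylcyclohex-1-en-1-yl trifluoromethanesulfonate | CC1=C(OS(=O)(=O)C(F)(F)F)C(C)(C)C[C@H](O[Si](C)(C)C(C)(C)C)C1 | intermediate
11 | (E)-3-methylpent-2-en-4-yn-1-ol | C#C/C(C)=C/CO | starting material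
12 | (2E)-5-[(4R)-4-(tert-butyldimethylsilyloxy)-2,6,6-trimethylcyclohex-1-en-1-yl]-3-methylpent-2-en-4-yn-1-ol | CC1=C(C#C/C(C)=C/CO)C(C)(C)C[C@H](O[Si](C)(C)C(C)(C)C)C1 | intermediate
13 | allylic bromide of 12 (ring-A C15 bromide) | CC1=C(C#C/C(C)=C/CBr)C(C)(C)C[C@H](O[Si](C)(C)C(C)(C)C)C1 | intermediate
14 | tributyl{(2E)-5-[(4R)-4-(tert-butyldimethylsilyloxy)-2,6,6-trimethylcyclohex-1-en-1-yl]-3-methylpent-2-en-4-yn-1-yl}phosphonium bromide | CC1=C(C#C/C(C)=C/C[P+](CCCC)(CCCC)CCCC)C(C)(C)C[C@H](O[Si](C)(C)C(C)(C)C)C1.[Br-] | intermediate
15 | (2E,4E,6E)-2,7-dimethylocta-2,4,6-trienedial | O=C/C(C)=C/C=C/C=C(C)/C=O | starting material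
16 | (2E,4E,6E,8E,10E)-13-[(4R)-4-(tert-butyldimethylsilyloxy)-2,6,6-trimethylcyclohex-1-en-1-yl]-2,7,11-trimethyltrideca-2,4,6,8,10-pentaen-12-ynal | CC1=C(C#C/C(C)=C/C=C/C(C)=C/C=C/C=C(C)/C=O)C(C)(C)C[C@H](O[Si](C)(C)C(C)(C)C)C1 | intermediate
17 | (E)-5-bromo-3-methylpent-3-en-1-yne | C#C/C(C)=C/CBr | intermediate
18 | tributyl[(2E)-3-methylpent-2-en-4-yn-1-yl]phosphonium bromide | C#C/C(C)=C/C[P+](CCCC)(CCCC)CCCC.[Br-] | intermediate
19 | (3'R)-3'-(tert-butyldimethylsilyloxy) ring-A C31 polyenyne (fragment 2), all-E, terminal alkyne at C7 | CC1=C(C#C/C(C)=C/C=C/C(C)=C/C=C/C=C(C)/C=C/C=C(C)/C#C)C(C)(C)C[C@H](O[Si](C)(C)C(C)(C)C)C1 | intermediate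
20 | lithium acetylide of 19 | CC1=C(C#C/C(C)=C/C=C/C(C)=C/C=C/C=C(C)/C=C/C=C(C)/C#C[Li])C(C)(C)C[C@H](O[Si](C)(C)C(C)(C)C)C1 | intermediate
21 | (3S,5S,6R,3'R)-3,3'-bis(tert-butyldimethylsilyloxy)-5-(trimethylsilyloxy)-7,8,7',8'-tetradehydro-5,6-dihydro-β,β-caroten-6-ol | CC1=C(C#C/C(C)=C/C=C/C(C)=C/C=C/C=C(C)/C=C/C=C(C)/C#C[C@]2(O)C(C)(C)C[C@H](O[Si](C)(C)C(C)(C)C)C[C@]2(C)O[Si](C)(C)C)C(C)(C)C[C@H](O[Si](C)(C)C(C)(C)C)C1 | intermediate
22 | (3S,5S,6S,3'R)-3,3'-bis(tert-butyldimethylsilyloxy)-5-(trimethylsilyloxy)-7',8'-didehydro-5,6-dihydro-β,β-caroten-6-ol | CC1=C(C#C/C(C)=C/C=C/C(C)=C/C=C/C=C(C)/C=C/C=C(C)/C=C/[C@]2(O)C(C)(C)C[C@H](O[Si](C)(C)C(C)(C)C)C[C@]2(C)O[Si](C)(C)C)C(C)(C)C[C@H](O[Si](C)(C)C(C)(C)C)C1 | intermediate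
23 | (3S,5S,6S,3'R)-7',8'-didehydro-5,6-dihydro-β,β-carotene-3,5,6,3'-tetrol (CNP0160593.1) | CC1=C(C#C/C(C)=C/C=C/C(C)=C/C=C/C=C(C)/C=C/C=C(C)/C=C/[C@]2(O)C(C)(C)C[C@H](O)C[C@]2(C)O)C(C)(C)C[C@H](O)C1 | target

## Step count and least certain steps

Total: 14 steps. Longest linear sequence: 11 steps (1, 2, 3, 6, 7, 8, 9, 11, 12, 13, 14). The ring-B branch (1, 2, 3, 4, 5) joins at step 12.

**Step 12 (key step).** The most likely failure is a sluggish or reversible addition to a carbonyl flanked by two quaternary carbons, leaving the C31 acetylide to decompose. Beyond that, facial selectivity could be incomplete if the ketone reacts through a twisted conformation, and silicon could move between O5 and the new alkoxide. The fallback makes the C6–C7 bond with a small acetylide and attaches the polyene afterwards; it sets out from 8, 11 and 16 and returns at 22. Enynol 11 is doubly deprotonated (n-BuLi) to the dilithium salt of (E)-3-methylpent-2-en-4-yn-1-ol F1 and added to 8, the classical way to alkynylate such ketones, giving the ring-B C15 enynediol F2. NaAlH2(OCH2CH2OCH3)2 reduces its C7≡C8 bond to give the ring-B C15 dienediol F3, and MnO2 oxidises the primary allylic alcohol to the ring-B C15 dienal F4. Separately, aldehyde 16 is reduced (NaBH4) to the ring-A C25 allylic alcohol F5, brominated (CBr4, PPh3) to the ring-A C25 allylic bromide F6 and quaternised with P(n-Bu)3 to the ring-A C25 tributylphosphonium bromide F7. Wittig condensation of F7 with F4 (NaOCH3) forms C11=C12 and gives 22.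

**Step 5.** Poor facial selectivity in the epoxidation is the main risk: peracid oxidations of related 3-oxygenated trimethylcyclohexene rings are often only moderately face-selective, and attack anti to the silyloxy group would give the C5 epimer. Partial loss of the trimethylsilyl group on work-up is a lesser risk. The fallback replaces substrate control by reagent control. It sets out from 4: the lithium enolate 5, generated as in step 4, is oxidised with an enantiopure (camphorsulfonyl)oxaziridine, the enantiomer chosen to match the required face, to give the ketol (2S,4S)-4-(tert-butyldimethylsilyloxy)-2-hydroxy-2,6,6-trimethylcyclohexanone F8. Silylation with Me3SiCl and imidazole returns to 8.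

**Step 11 (and, in the same way, step 9).** The ylide from 18 is delocalised onto C9, so erosion of the C9=C10 geometry during olefination is the concern, together with Z-alkene at the new C11=C12 bond. Equilibration cannot repair a 9Z isomer, because next to a triple bond it is not disfavoured. The fallback reverses the polarity so that no ylide sits beside the enyne. It sets out from 16 and 11 and returns at 19: 16 is taken through the ring-A C25 allylic alcohol F5 and the ring-A C25 allylic bromide F6 to the ring-A C25 tributylphosphonium bromide F7 as above, 11 is oxidised with MnO2 to (E)-3-methylpent-2-en-4-ynal F9, and Wittig condensation of F7 with F9 (NaOCH3) gives 19.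

**Step 13.** The reduction depends on a free 6-hydroxyl. If silicon has moved from O5 to O6, no hydride is delivered and forcing conditions would begin to attack the conjugated enyne at C7'≡C8'. The fallback changes the order of events. It sets out from 21 and returns at 23: n-Bu4NF first removes all three silyl groups to give the acetylenic tetrol F10, which is then added to an excess of NaAlH2(OCH2CH2OCH3)2 so that each hydroxyl is capped by its own aluminate; only C7≡C8, next to the 6-alkoxide, should be reduced, giving 23 directly.

## Further compounds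

F1 | step 12 | dilithium salt of (E)-3-methylpent-2-en-4-yn-1-ol | [Li]C#C/C(C)=C/CO[Li]
F2 | step 12 | ring-B C15 enynediol (3-O-tert-butyldimethylsilyl, 5-O-trimethylsilyl, 6-OH, C7≡C8, C11-OH) | OC/C=C(C)/C#C[C@]1(O)C(C)(C)C[C@H](O[Si](C)(C)C(C)(C)C)C[C@]1(C)O[Si](C)(C)C
F3 | step 12 | ring-B C15 (7E,9E)-dienediol | OC/C=C(C)/C=C/[C@]1(O)C(C)(C)C[C@H](O[Si](C)(C)C(C)(C)C)C[C@]1(C)O[Si](C)(C)C
F4 | step 12 | ring-B C15 (7E,9E)-dienal | O=C/C=C(C)/C=C/[C@]1(O)C(C)(C)C[C@H](O[Si](C)(C)C(C)(C)C)C[C@]1(C)O[Si](C)(C)C
F5 | step 12 | ring-A C25 allylic alcohol (reduction product of 16) | CC1=C(C#C/C(C)=C/C=C/C(C)=C/C=C/C=C(C)/CO)C(C)(C)C[C@H](O[Si](C)(C)C(C)(C)C)C1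
F6 | step 12 | ring-A C25 allylic bromide | CC1=C(C#C/C(C)=C/C=C/C(C)=C/C=C/C=C(C)/CBr)C(C)(C)C[C@H](O[Si](C)(C)C(C)(C)C)C1
F7 | step 12 | ring-A C25 tributylphosphonium bromide | CC1=C(C#C/C(C)=C/C=C/C(C)=C/C=C/C=C(C)/C[P+](CCCC)(CCCC)CCCC)C(C)(C)C[C@H](O[Si](C)(C)C(C)(C)C)C1.[Br-]
F8 | step 5 | (2S,4S)-4-(tert-butyldimethylsilyloxy)-2-hydroxy-2,6,6-trimethylcyclohexanone | O=C1C(C)(C)C[C@H](O[Si](C)(C)C(C)(C)C)C[C@]1(C)O
F9 | step 11 | (E)-3-methylpent-2-en-4-ynal | C#C/C(C)=C/C=O
F10 | step 13 | (3S,5S,6R,3'R)-7,8,7',8'-tetradehydro-5,6-dihydro-β,β-carotene-3,5,6,3'-tetrol | CC1=C(C#C/C(C)=C/C=C/C(C)=C/C=C/C=C(C)/C=C/C=C(C)/C#C[C@]2(O)C(C)(C)C[C@H](O)C[C@]2(C)O)C(C)(C)C[C@H](O)C1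
A1 | alternative 1 | ring-B C31 triol polyenyne with terminal alkyne at C7' | C#C/C(C)=C/C=C/C(C)=C/C=C/C=C(C)/C=C/C=C(C)/C=C/[C@]1(O)C(C)(C)C[C@H](O)C[C@]1(C)O
A2 | alternative 1 | target carrying one tert-butyldimethylsilyl ether on ring A | CC1=C(C#C/C(C)=C/C=C/C(C)=C/C=C/C=C(C)/C=C/C=C(C)/C=C/[C@]2(O)C(C)(C)C[C@H](O)C[C@]2(C)O)C(C)(C)C[C@H](O[Si](C)(C)C(C)(C)C)C1
A3 | alternative 2 | silylated ring-B C6 carbaldehyde | O=C[C@]1(O[Si](C)(C)C)C(C)(C)C[C@H](O[Si](C)(C)C(C)(C)C)C[C@]1(C)O[Si](C)(C)C
A4 | alternative 2 | ring-A C30 triphenylphosphonium bromide (phosphorus on C8) | CC1=C(C#C/C(C)=C/C=C/C(C)=C/C=C/C=C(C)/C=C/C=C(C)/C[P+](c2ccccc2)(c2ccccc2)c2ccccc2)C(C)(C)C[C@H](O)C1.[Br-]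
A5 | alternative 2 | target silylated on ring B | CC1=C(C#C/C(C)=C/C=C/C(C)=C/C=C/C=C(C)/C=C/C=C(C)/C=C/[C@]2(O[Si](C)(C)C)C(C)(C)C[C@H](O[Si](C)(C)C(C)(C)C)C[C@]2(C)O[Si](C)(C)C)C(C)(C)C[C@H](O)C1
A6 | alternative 3 | ring-A C20 benzothiazolyl sulfone (sulfur on C15') | CC1=C(C#C/C(C)=C/C=C/C(C)=C/CS(=O)(=O)c2nc3ccccc3s2)C(C)(C)C[C@H](O[Si](C)(C)C(C)(C)C)C1
A7 | alternative 3 | ring-B C20 aldehyde (aldehyde at C15) | O=C/C=C(C)/C=C/C=C(C)/C=C/[C@]1(O[Si](C)(C)C)C(C)(C)C[C@H](O[Si](C)(C)C(C)(C)C)C[C@]1(C)O[Si](C)(C)C
A8 | alternative 3 | fully silylated target | CC1=C(C#C/C(C)=C/C=C/C(C)=C/C=C/C=C(C)/C=C/C=C(C)/C=C/[C@]2(O[Si](C)(C)C)C(C)(C)C[C@H](O[Si](C)(C)C(C)(C)C)C[C@]2(C)O[Si](C)(C)C)C(C)(C)C[C@H](O[Si](C)(C)C(C)(C)C)C1
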